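The earlier runs and the new flask stem from a simulated flask for substances that don't exist, noise included.

1. Whatever happens in these flasks, each Wy charged stands as free Wy, as Rx, as RxLy or inside a catalyst form (WyEk, JoWyEk, Wu). Those forms together can hold no more of it than the Ek charged.

| flask | Wy | Jo | Ek | remark | time |
|---|---|---|---|---|---|
| alpha | 20 mM | 1 equiv | 0.91 mol% | run made earlier |  |
| gamma | 20 mM | 1 equiv | 4.2 mol% | run made earlier |  |
| maple | 20 mM | 1.00 equiv | 2 mol% |  | 50 min |
| larch | 20 mM | 1.00 equiv | 4 mol% |  | 50 min |
| elm | 20 mM | 1.00 equiv | 1 mol% |  | 50 min |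

| run | time / min | Rx / % | WyEk / % | Wy / % | RxLy / % |
|---|---|---|---|---|---|
| alpha | 5.00 | 1.4 | 0 | 97.1 | 0 |
| alpha | 10.0 | 5.7 | 0.4 | 93.7 | 0 |
| alpha | 15.0 | 7.8 | 0 | 88.2 | 1.8 |
| alpha | 20.0 | 11.9 | 0.2 | 86.6 | 0.6 |
| alpha | 25.0 | 12.6 | 0.3 | 85.7 | 1.1 |
| gamma | 2.00 | 3.1 | 2.3 | 94.4 | 0 |
| gamma | 6.00 | 12.0 | 1.7 | 82.7 | 0.4 |
| gamma | 12.0 | 25.7 | 0.3 | 70.6 | 1.0 |
| gamma | 20.0 | 32.5 | 0.4 | 58.3 | 3.9 |
| gamma | 25.0 | 37.0 | 2.3 | 53.5 | 7.7 |

(readings scatter by 1 percentage point)

- which of these there is most of at the end, counted by the Wy in it, maple (Rx / WyEk / RxLy / Wy)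
- which of these there is most of at the end, counted by the Wy in it, larch (Rx / WyEk / RxLy / Wy)
- which of these there is most of at the end, counted by the Wy in it, elm (Rx / WyEk / RxLy / Wy)
- how much there is at the end of the one of these that leads, in percent of the Wy charged: maple
- how much there is at the end of the one of these that leads, in percent of the Wy charged: larch
- how much there is at the end of the one of these that leads, in percent of the Wy charged: elm

- the numbers in the tables scatter by 1 percentage point (one standard deviation)
- on the list of suspects stand: Wy + Ek -> WyEk; Jo + WyEk <-> JoWyEk; JoWyEk <-> Ly + Wu; Wu -> Ek + Rx; Rx + Ly -> RxLy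

2. My reckoning rests on the dose: the Ek loading, as a fraction of the Wy charged, times the time. If the rate scales with the Ek charged, then at this charge of Wy and Jo, equal doses leave equal Wy. The readings roughly agree: alpha at 25.0 min has dose 0.228 min and Wy 85.7%, and gamma at 6.00 min has dose 0.252 min and Wy 82.7%.

3. You can solve two extreme versions in your head, both pinned to gamma's last reading, at dose 1.05 min. In the pseudo-first-order version the rate follows [Wy], so Wy decays exponentially with dose. In the second-order version the rate follows [Wy][Jo], with [Jo] equal to [Wy], so Wy left is 1/(1 + dose/half-dose). Here the half-dose, the dose at which Wy stands at half in this version, is 1.21 min.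

4. The chain on the list takes up Wy at one step and Jo at the next, so I expect the real flask to lie about between the versions, give or take the scatter of the one reading they are pinned to. The half-dose is the crossing. Maple has dose 1.00 min and elm 0.500 min, both below it , so the second-order version leaves Wy at 54.8% in maple and 70.8% in elm, and I expect Wy to lead in both. Larch has dose 2.00 min, above it, so the pseudo-first-order version leaves Wy at about 30.4% and the second-order version at about 37.7%, estimates and not bounds, and the lead is open.

5. The forecast takes the second-order version. It gives Wy at 54.5% in maple, Wy at 70.5% in elm and Rx at 40% in larch, adding: “In larch, Rx narrowly beats Wy, so that call is close.”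

6. The flasks give Wy at 54.5% in maple, Wy at 72.8% in elm and Rx at 39.8% in larch, with Wy at 30.0% there. The forecast held on each count.

    Wy + Ek → WyEk (k = 2.06 /M/s)
    Jo + WyEk ⇌ JoWyEk (K = 48.7 /M, k = 3.67 /M/s)
    JoWyEk ⇌ Ly + Wu (K = 0.00730 M, k = 0.104 /s)
    Wu → Ek + Rx (k = 0.0371 /s)
    Rx + Ly → RxLy (k = 0.0430 /M/s)

7. Maple at 50.0 min and larch at 25.0 min share a dose of 1.00 min, and Wy stands at 54.5% in maple and 54.2% in larch. Neither flask has come to rest at 50 min. Ten times the time, 500 min, gives maple a dose of 10.0 min, many half-doses, and at 500 min Wy stands at 0%. Rx, though, does not stay: in maple it goes from 31.0% at 50.0 min to 5.79% at 500 min, with RxLy then at 94.0%. In larch Rx goes from 39.8% at 50.0 min to 4.63% at 500 min, with RxLy then at 95.2%.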